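**Retrosynthetic overview**
1. Feature: ring B carries oxygen at C6 and C9 in a para relationship, with the C17 methyl on C8 and the C20 carbon on C10 flanking C9. This is the pattern of methyl 5-methyl-3,6-dioxocyclohexa-1,4-diene-1-carboxylate (5).
2. Key disconnection: ring A by an enantioselective quinone Diels–Alder reaction of 5 (C5=C10) with silyloxydiene ester 10 (bonds C4–C5 and C1–C10). C19 arrives as a benzyl ester so that it can be told apart from the C20 methyl ester.
3. Ring B is then adjusted (C7=C8 reduced, C5 and C8 epimerised, C6 reduced and silylated before C4 becomes quaternary), C4 is methylated anti to C20, C3 is deoxygenated, and C20 is reduced onto C19 (δ-lactone).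
4. Side chain: vinyl addition to the C9 ketone, B-alkyl Suzuki coupling with iodoallylic alcohol 27, Sharpless epoxidation with 5-exo epoxide opening by the 9-OH (sets C13), glycol cleavage, oxidation and γ-lactonisation.
5. Ring order: B (quinone) → A (cycloaddition) → 19,20-lactone → spiro-tetrahydrofuran → spiro-γ-lactone.

Key step: step 7

Remark on notation: labdane numbering is used (C17 = 8-methyl, C18 = 4-methyl, C19 = carboxyl carbon on C4, C20 = carbon on C10; C16′ is an extra carbinol carbon that is excised in step 24); α/β refer to the drawing with C20 on the β face.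
Assumption: the (S,S)-t-Bu-box complex of Cu(OTf)2 is taken to shield the face of the chelated quinone that leads to adduct 11 as drawn; should the opposite sense be found, the (R,R)-ligand is used and nothing else changes.

**Route**

Step 1
Reactants: 1 3-methylsalicylic acid
Product: 3 2,5-dihydroxy-3-methylbenzoic acid, via aryl sulfate 2 (not isolated)
Conditions: K2S2O8, aq. NaOH, 0 °C → rt; then aq. HCl, 90 °C
Reagents that add atoms: potassium persulfate, [K+].[K+].[O-]S(=O)(=O)OOS(=O)(=O)[O-]
Why: Elbs persulfate oxidation, in which the phenolate is sulfated para to oxygen (both ortho positions are blocked by CO2H and CH3) and the aryl sulfate is then hydrolysed by acid.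

Step 2
Reactants: 3 2,5-dihydroxy-3-methylbenzoic acid
Product: 4 methyl 2,5-dihydroxy-3-methylbenzoate
Conditions: MeOH, H2SO4 (cat.), reflux
Reagents that add atoms: methanol, CO
Why: Fischer esterification of the carboxylic acid, the phenols being inert under these conditions.

Step 3
Reactants: 4 methyl 2,5-dihydroxy-3-methylbenzoate
Product: 5 methyl 5-methyl-3,6-dioxocyclohexa-1,4-diene-1-carboxylate
Conditions: Ag2O, Na2SO4, CH2Cl2, rt, dark; filtered and used at once
Reagents that add atoms: none
Why: mild two-electron oxidation of a hydroquinone to the p-benzoquinone, the standard way to make a sensitive 2-alkoxycarbonyl quinone immediately before use.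

Step 4
Reactants: 6 benzyl acetate; 7 acrolein
Product: 8 benzyl 3-hydroxypent-4-enoate (racemic)
Conditions: LiN(i-Pr)2, THF, −78 °C; then 7; aq. NH4Cl
Reagents that add atoms: none
Why: aldol addition of the lithium ester enolate to the aldehyde carbonyl of acrolein (1,2-addition at −78 °C); the carbinol centre is destroyed in step 5.

Step 5
Reactants: 8 benzyl 3-hydroxypent-4-enoate
Product: 9 benzyl 3-oxopent-4-enoate
Conditions: Dess–Martin periodinane, CH2Cl2, 0 °C; used crude
Reagents that add atoms: none
Why: Dess–Martin oxidation of the allylic alcohol to the vinyl ketone of a β-keto ester under neutral conditions that spare this polymerisation-prone compound.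

Step 6
Reactants: 9 benzyl 3-oxopent-4-enoate
Product: 10 benzyl (Z)-3-(tert-butyldimethylsilyloxy)penta-2,4-dienoate
Conditions: TBSOTf, Et3N, CH2Cl2, −78 → 0 °C
Reagents that add atoms: tert-butyldimethylsilyl triflate, CC(C)(C)[Si](C)(C)OS(=O)(=O)C(F)(F)F
Why: soft enolisation and O-silylation of the β-keto ester, which should give the (Z)-enol ether (silyloxy and ester cis) and so places the ester on the outside of the s-cis diene.

Step 7
Reactants: 5 methyl 5-methyl-3,6-dioxocyclohexa-1,4-diene-1-carboxylate; 10 benzyl (Z)-3-(tert-butyldimethylsilyloxy)penta-2,4-dienoate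
Product: 11 cis-fused ene-dione adduct (10β-CO2Me, 5β-H, 4α-CO2Bn, C2=C3 enol TBS ether, C7=C8, 6,9-dione)
Conditions: Cu(OTf)2 (10 mol %, divalent copper), (S,S)-t-Bu-box (11 mol %), 4 Å MS, CH2Cl2, −78 → −40 °C
Reagents that add atoms: none
Why: The quinone binds the copper complex through the C9 carbonyl and the ester carbonyl (six-membered chelate), which activates only the C5=C10 bond, and the silyloxydiene adds to it in an asynchronous endo [4+2] cycloaddition in which the enol-ether carbon C4 bonds to C5 and C1 then closes on C10. The closest known reaction type is the Lewis-acid-catalysed enantioselective Diels–Alder reaction of 2-alkoxycarbonyl-1,4-benzoquinones with 2-silyloxydienes, together with Cu(OTf)2–bis(oxazoline) catalysis of chelating 1,3-dicarbonyl dienophiles. Ring A closes as a six-membered carbocycle by intermolecular suprafacial [4+2] closure, both new σ bonds forming on one face of the quinone, which is why the ring fusion is cis. C10 is set by the chiral copper complex, whose tert-butyl groups shield one face of the chelated ene-dione; C5 follows from suprafacial addition (H5 cis to the C10 ester); C4 follows from the (Z)-diene geometry and the endo transition state and is later enolised. The step needs site selectivity (C5=C10 over the methylated C7=C8), regioselectivity and facial selectivity: chelation and the ester secure the first, the polarisation of the diene (nucleophilic C4) against the ester-activated C5 the second, and the ligand the third.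

Step 8
Reactants: 11 cis-fused ene-dione adduct
Product: 12 cis-fused 6,9-dione (C7–C8 saturated, C8 epimers)
Conditions: Zn dust, AcOH (10 equiv), THF, 0 °C
Reagents that add atoms: none
Why: zinc/acetic acid reduction of the 2-ene-1,4-dione, which is chemoselective for the C7=C8 bond and leaves the enol silyl ether, both esters and C5 untouched.

Step 9
Reactants: 12 cis-fused 6,9-dione
Product: 13 trans-fused 6,9-dione (5α-H, 8α-CH3, 10β-CO2Me, 4α-CO2Bn, C2=C3 enol TBS ether)
Conditions: DBU (0.3 equiv), PhMe, rt → 40 °C; recovered cis isomer re-equilibrated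
Reagents that add atoms: none
Why: base-mediated epimerisation under thermodynamic control at the two ketone α-carbons, where C5 (α to the C6 ketone) should settle in the trans-decalin while C4 is still a CH carbon with an equatorial ester, and C8 (α to the C9 ketone) should settle with the methyl equatorial (α).

Step 10
Reactants: 13 trans-fused 6,9-dione
Product: 14 6β-hydroxy-9-ketone
Conditions: LiBH(s-Bu)3, THF, −78 °C; AcOH added at −78 °C
Reagents that add atoms: none
Why: bulky-hydride reduction, which takes only the C6 ketone (C9 is flanked by the quaternary C10 and by C8) and delivers hydride from the α face because the axial C10 ester blocks the β face, giving the axial 6β-alcohol; cold acidic quench keeps the alkoxide from attacking the C20 ester.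

Step 11
Reactants: 14 6β-hydroxy-9-ketone
Product: 15 6β-TBS ether
Conditions: TBSOTf, 2,6-lutidine, CH2Cl2, −40 → 0 °C
Reagents that add atoms: tert-butyldimethylsilyl triflate, CC(C)(C)[Si](C)(C)OS(=O)(=O)C(F)(F)F
Why: silylation of the secondary alcohol with a silyl triflate and a hindered base, done before C4 is quaternary so that the 6β-oxygen can never lactonise onto C19 or C20 and C5 can no longer epimerise.

Step 12
Reactants: 15 6β-TBS ether
Product: 16 3-oxo β-keto ester (6β-OTBS, 9-oxo; C4 epimers and enol)
Conditions: Bu4NF, AcOH (1:1), THF, 0 °C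
Reagents that add atoms: none
Why: buffered fluoride cleavage of the silyl enol ether, which is far more labile than the hindered secondary alkyl silyl ether, releasing the C3 ketone of the β-keto ester.

Step 13
Reactants: 16 3-oxo β-keto ester
Product: 17 4α-methyl-4β-(benzyloxycarbonyl)-3,9-dione (6β-OTBS, 10β-CO2Me)
Conditions: K2CO3, MeI, acetone, 45 °C
Reagents that add atoms: iodomethane, CI
Why: C-alkylation of the β-keto ester enolate, in which methyl iodide approaches C4 from the α face because the β face is closed by the axial C10 ester and the 6β-silyloxy group, so that the methyl is α and the C19 ester is β, cis to C20.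

Step 14
Reactants: 17 4α-methyl-4β-(benzyloxycarbonyl)-3,9-dione
Product: 18 3,3-(ethylenedithio) derivative of 17
Conditions: HSCH2CH2SH, BF3·OEt2 (0.5 equiv), CH2Cl2, −20 → 0 °C
Reagents that add atoms: ethane-1,2-dithiol, SCCS
Why: Lewis-acid dithioketalisation, selective for the C3 ketone because the C9 ketone lies between a quaternary and a tertiary carbon.

Step 15
Reactants: 18 3,3-(ethylenedithio) derivative
Product: 19 6β-OTBS-9-oxo 19-oic acid 20-methyl ester (C3 = CH2)
Conditions: Raney Ni (W-2), H2 (1 atm), EtOH, 50 °C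
Reagents that add atoms: none
Why: Mozingo desulfurisation of the dithiolane to CH2 with hydrogenolysis of the benzyl ester on the same catalyst, which frees the C19 acid while the C20 methyl ester and the hindered C9 ketone should remain.

Step 16
Reactants: 19 19-oic acid 20-methyl ester
Product: 21 9-hydroxy-19,20-olide (6β-OTBS; C9 epimers), via dihydroxy acid 20 (not isolated)
Conditions: LiBHEt3 (6 equiv), THF, 0 °C → rt; 1 M HCl, 0 °C; then PPTS (cat.), PhMe, 60 °C
Reagents that add atoms: none
Why: hydride reduction in which the first equivalent converts the acid into an unreactive lithium carboxylate, the C20 methyl ester and the C9 ketone are reduced, and the 20-hydroxy 19-acid (1,3-diaxial) then lactonises to the δ-lactone under mild acid; C9 is reduced first so that the free C20 alkoxide cannot undergo retro-aldol loss of formaldehyde.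

Step 17
Reactants: 21 9-hydroxy-19,20-olide
Product: 22 9-oxo-19,20-olide (6β-OTBS, 8α-CH3)
Conditions: Dess–Martin periodinane, CH2Cl2, rt
Reagents that add atoms: none
Why: Dess–Martin oxidation of the hindered secondary alcohol back to the C9 ketone without epimerising C8.

Step 18
Reactants: 22 9-oxo-19,20-olide
Product: 23 9α-hydroxy-9β-vinyl-19,20-olide
Conditions: CH2=CHMgBr, CeCl3 (anhydrous), THF, −78 → 0 °C; aq. NH4Cl
Reagents that add atoms: vinylmagnesium bromide, C=C[Mg]Br
Why: cerium-mediated Grignard addition (suppresses enolisation towards C8) to the ketone rather than the hindered lactone, where the nucleophile should enter along the equatorial direction, trans to the 8α-methyl and away from the three syn-axial α-hydrogens at C1, C5 and C7, giving 9β-vinyl and 9α-OH.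

Step 19
Reactants: 24 but-3-yn-1-ol
Product: 25 tert-butyl(but-3-yn-1-yloxy)dimethylsilane
Conditions: TBSCl, imidazole, DMF, rt
Reagents that add atoms: tert-butyldimethylsilyl chloride, CC(C)(C)[Si](C)(C)Cl
Why: standard silylation of a primary alcohol.

Step 20
Reactants: 25 tert-butyl(but-3-yn-1-yloxy)dimethylsilane
Product: 26 5-(tert-butyldimethylsilyloxy)pent-2-yn-1-ol
Conditions: n-BuLi, THF, −78 °C; (CH2O)n, −78 °C → rt; aq. NH4Cl
Reagents that add atoms: paraformaldehyde (as formaldehyde), C=O
Why: addition of the lithium acetylide to formaldehyde (hydroxymethylation of a terminal alkyne).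

Step 21
Reactants: 26 5-(tert-butyldimethylsilyloxy)pent-2-yn-1-ol
Product: 27 (Z)-5-(tert-butyldimethylsilyloxy)-3-iodopent-2-en-1-ol
Conditions: NaAlH2(OCH2CH2OMe)2, THF, 0 °C → rt; then I2, −78 °C
Reagents that add atoms: iodine, II
Why: hydroxyl-directed trans-hydroalumination of the propargylic alcohol followed by iodinolysis, which puts iodine on the distal alkyne carbon (C13) cis to the CH2OH group with defined geometry.

Step 22
Reactants: 23 9α-hydroxy-9β-vinyl-19,20-olide; 27 (Z)-5-(tert-butyldimethylsilyloxy)-3-iodopent-2-en-1-ol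
Product: 29 allylic alcohol with the C13=C16 alkene (C12 cis to CH2OH, 13E), via alkylborane 28 (not isolated)
Conditions: 9-BBN-H, THF, 0 °C → rt; then 27, PdCl2(dppf) (5 mol %), AsPh3, Cs2CO3, DMF/THF/H2O, rt
Reagents that add atoms: none
Why: anti-Markovnikov hydroboration of the vinyl group (boron on C12) followed by B-alkyl Suzuki–Miyaura coupling, which forms C12–C13 with retention of the alkenyl iodide geometry.

Step 23
Reactants: 29 allylic alcohol
Product: 31 9α,13-epoxy (spiro-tetrahydrofuran) 16,16′-diol (13S,16R), via epoxy alcohol 30 (not isolated)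
Conditions: Ti(OiPr)4 (10 mol %), D-(−)-diisopropyl tartrate (12 mol %), t-BuOOH, 4 Å MS, CH2Cl2, −20 °C; then CSA (10 mol %), CH2Cl2, 0 °C
Reagents that add atoms: tert-butyl hydroperoxide, CC(C)(C)OO
Why: Sharpless asymmetric epoxidation sets the epoxide by reagent control (the D-(−)-tartrate gives the (13R,16R)-epoxy alcohol, the series opposite to the 2S epoxy alcohols obtained with the L-(+)-tartrate), and acid-catalysed 5-exo opening by the tertiary 9-OH at the tertiary epoxide carbon with inversion then closes the tetrahydrofuran and fixes C13 as in the target.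

Step 24
Reactants: 31 spiro-tetrahydrofuran 16,16′-diol
Product: 32 C16 aldehyde (9α,13-epoxy, 15-OTBS, 6β-OTBS, 19,20-olide)
Conditions: NaIO4, THF/pH 7 buffer, 0 °C
Reagents that add atoms: none
Why: periodate glycol cleavage, which removes C16′ and leaves a non-enolisable α-alkoxy aldehyde on the quaternary C13.

Step 25
Reactants: 32 C16 aldehyde
Product: 33 C16 carboxylic acid
Conditions: NaClO2, NaH2PO4, 2-methylbut-2-ene, t-BuOH/H2O, rt
Reagents that add atoms: sodium chlorite, [Na+].[O-]Cl=O
Why: Pinnick oxidation of the aldehyde to the acid, compatible with silyl ethers, the lactone and the tertiary ethers.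

Step 26
Reactants: 33 C16 carboxylic acid
Product: 35 CNP0393616.1, via dihydroxy acid 34 (not isolated)
Conditions: HF·pyridine, THF/pyridine, 0 °C → rt
Reagents that add atoms: none
Why: buffered acidic fluoride desilylation of both silyl ethers, after which the γ-hydroxy acid on the quaternary C13 closes to the 16,15-lactone; mild, non-basic conditions are chosen so that the free 6β-hydroxyl should not exchange with the 19,20-lactone.

**Compound list**
1 | 3-methylsalicylic acid | Cc1cccc(C(=O)O)c1O | starting material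
2 | 3-carboxy-4-hydroxy-5-methylphenyl hydrogen sulfate (not isolated) | Cc1cc(OS(=O)(=O)O)cc(C(=O)O)c1O | intermediate
3 | 2,5-dihydroxy-3-methylbenzoic acid | Cc1cc(O)cc(C(=O)O)c1O | intermediate
4 | methyl 2,5-dihydroxy-3-methylbenzoate | COC(=O)c1cc(O)cc(C)c1O | intermediate
5 | methyl 5-methyl-3,6-dioxocyclohexa-1,4-diene-1-carboxylate | COC(=O)C1=CC(=O)C=C(C)C1=O | intermediate
6 | benzyl acetate | CC(=O)OCc1ccccc1 | starting material
7 | acrolein | C=CC=O | starting material
8 | benzyl 3-hydroxypent-4-enoate (racemic) | C=CC(O)CC(=O)OCc1ccccc1 | intermediate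
9 | benzyl 3-oxopent-4-enoate | C=CC(=O)CC(=O)OCc1ccccc1 | intermediate
10 | benzyl (Z)-3-(tert-butyldimethylsilyloxy)penta-2,4-dienoate | C=C/C(O[Si](C)(C)C(C)(C)C)=C/C(=O)OCc1ccccc1 | intermediate
11 | cis-fused ene-dione adduct (10β-CO2Me, 5β-H, 4α-CO2Bn, C2=C3 enol TBS ether, C7=C8) | CC1=CC(=O)[C@@H]2[C@H](C(=O)OCc3ccccc3)C(O[Si](C)(C)C(C)(C)C)=CC[C@]2(C(=O)OC)C1=O | intermediate
12 | cis-fused 6,9-dione (C8 epimers) | CC1CC(=O)[C@@H]2[C@H](C(=O)OCc3ccccc3)C(O[Si](C)(C)C(C)(C)C)=CC[C@]2(C(=O)OC)C1=O | intermediate
13 | trans-fused 6,9-dione (5α-H, 8α-CH3) | C[C@@H]1CC(=O)[C@@H]2[C@](C(=O)OC)(CC=C(O[Si](C)(C)C(C)(C)C)[C@H]2C(=O)OCc2ccccc2)C1=O | intermediate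
14 | 6β-hydroxy-9-ketone | C[C@@H]1C[C@@H](O)[C@@H]2[C@](C(=O)OC)(CC=C(O[Si](C)(C)C(C)(C)C)[C@H]2C(=O)OCc2ccccc2)C1=O | intermediate
15 | 6β-TBS ether | C[C@@H]1C[C@@H](O[Si](C)(C)C(C)(C)C)[C@@H]2[C@](C(=O)OC)(CC=C(O[Si](C)(C)C(C)(C)C)[C@H]2C(=O)OCc2ccccc2)C1=O | intermediate
16 | 3-oxo β-keto ester (C4 epimers and enol) | C[C@@H]1C[C@@H](O[Si](C)(C)C(C)(C)C)[C@@H]2[C@](C(=O)OC)(CCC(=O)C2C(=O)OCc2ccccc2)C1=O | intermediate
17 | 4α-methyl-4β-(benzyloxycarbonyl)-3,9-dione | C[C@@H]1C[C@@H](O[Si](C)(C)C(C)(C)C)[C@@H]2[C@](C(=O)OC)(CCC(=O)[C@]2(C)C(=O)OCc2ccccc2)C1=O | intermediate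
18 | 3,3-(ethylenedithio) derivative of 17 | C[C@@H]1C[C@@H](O[Si](C)(C)C(C)(C)C)[C@@H]2[C@](C(=O)OC)(CCC3(SCCS3)[C@]2(C)C(=O)OCc2ccccc2)C1=O | intermediate
19 | 6β-OTBS-9-oxo 19-oic acid 20-methyl ester | C[C@@H]1C[C@@H](O[Si](C)(C)C(C)(C)C)[C@@H]2[C@](C(=O)OC)(CCC[C@]2(C)C(=O)O)C1=O | intermediate
20 | 9,20-dihydroxy-19-oic acid (C9 epimers; not isolated) | C[C@@H]1C[C@@H](O[Si](C)(C)C(C)(C)C)[C@@H]2[C@](CO)(CCC[C@]2(C)C(=O)O)C1O | intermediate
21 | 9-hydroxy-19,20-olide (C9 epimers) | C[C@@H]1C[C@@H](O[Si](C)(C)C(C)(C)C)[C@@H]2[C@]3(CCC[C@]2(C)C(=O)OC3)C1O | intermediate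
22 | 9-oxo-19,20-olide | C[C@@H]1C[C@@H](O[Si](C)(C)C(C)(C)C)[C@@H]2[C@]3(CCC[C@]2(C)C(=O)OC3)C1=O | intermediate
23 | 9α-hydroxy-9β-vinyl-19,20-olide | C[C@@H]1C[C@@H](O[Si](C)(C)C(C)(C)C)[C@@H]2[C@]3(CCC[C@]2(C)C(=O)OC3)[C@@]1(O)C=C | intermediate
24 | but-3-yn-1-ol | C#CCCO | starting material
25 | tert-butyl(but-3-yn-1-yloxy)dimethylsilane | C#CCCO[Si](C)(C)C(C)(C)C | intermediate
26 | 5-(tert-butyldimethylsilyloxy)pent-2-yn-1-ol | OCC#CCCO[Si](C)(C)C(C)(C)C | intermediate
27 | (Z)-5-(tert-butyldimethylsilyloxy)-3-iodopent-2-en-1-ol | OC/C=C(\I)CCO[Si](C)(C)C(C)(C)C | intermediate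
28 | B-alkyl-9-BBN from 23, boron on C12 (not isolated) | C[C@@H]1C[C@@H](O[Si](C)(C)C(C)(C)C)[C@@H]2[C@]3(CCC[C@]2(C)C(=O)OC3)[C@@]1(O)CCB1C2CCCC1CCC2 | intermediate
29 | allylic alcohol with C13=C16 alkene (C12 cis to CH2OH) | C[C@@H]1C[C@@H](O[Si](C)(C)C(C)(C)C)[C@@H]2[C@]3(CCC[C@]2(C)C(=O)OC3)[C@@]1(O)CC/C(CCO[Si](C)(C)C(C)(C)C)=C\CO | intermediate
30 | (13R,16R)-13,16-epoxy alcohol (not isolated) | C[C@@H]1C[C@@H](O[Si](C)(C)C(C)(C)C)[C@@H]2[C@]3(CCC[C@]2(C)C(=O)OC3)[C@@]1(O)CC[C@]1(CCO[Si](C)(C)C(C)(C)C)O[C@@H]1CO | intermediate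
31 | 9α,13-epoxy 16,16′-diol (13S,16R) | C[C@@H]1C[C@@H](O[Si](C)(C)C(C)(C)C)[C@@H]2[C@]3(CCC[C@]2(C)C(=O)OC3)[C@@]12CC[C@@](CCO[Si](C)(C)C(C)(C)C)(O2)[C@H](O)CO | intermediate
32 | C16 aldehyde | C[C@@H]1C[C@@H](O[Si](C)(C)C(C)(C)C)[C@@H]2[C@]3(CCC[C@]2(C)C(=O)OC3)[C@@]12CC[C@@](CCO[Si](C)(C)C(C)(C)C)(O2)C=O | intermediate
33 | C16 carboxylic acid | C[C@@H]1C[C@@H](O[Si](C)(C)C(C)(C)C)[C@@H]2[C@]3(CCC[C@]2(C)C(=O)OC3)[C@@]12CC[C@@](CCO[Si](C)(C)C(C)(C)C)(O2)C(=O)O | intermediate
34 | 6β,15-dihydroxy C16 acid (not isolated) | C[C@@H]1C[C@@H](O)[C@@H]2[C@]3(CCC[C@]2(C)C(=O)OC3)[C@@]12CC[C@@](CCO)(O2)C(=O)O | intermediate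
35 | CNP0393616.1 | C[C@@H]1C[C@@H](O)[C@@H]2[C@]3(CCC[C@]2(C)C(=O)OC3)[C@@]12CC[C@@]1(CCOC1=O)O2 | target

**Counts**
Total steps: 26. Longest linear sequence: 20 steps (steps 1–3, 7–18, 22–26).

**Steps most likely to fail, with fallbacks**

Step 9. The thermodynamic bias at C5 may be small, because the axial C10 ester and the two ring B carbonyls both lower the usual preference for the trans-decalin, so the equilibration may stall at a cis/trans mixture. The fallback sets out from 11 and returns at 18; it keeps C5 planar while C4 is alkylated and protonates C5 only when C4 is quaternary. Ac2O/Et3N/DMAP would convert 11 into the C5=C6 dienol acetate F1 (C5 is the only enolisable position of the ene-dione). HF·pyridine would release the β-keto ester F2. K2CO3/MeI would methylate C4 anti to the axial C10 ester to give the C4-methylated dienol acetate F3. Aqueous HCl in THF would hydrolyse the enol acetate, with C5 protonated from the α face under both kinetic and thermodynamic control, to give the trans-fused ene-trione F4. Zn/AcOH followed by DBU (C8 only) would give the saturated trione F5, and ethane-1,2-dithiol/BF3·OEt2 the C3 dithiolane F6. LiBH(s-Bu)3 at −78 °C, with the lithium alkoxide silylated in situ by TBSOTf before it can attack either axial ester, would give 18.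

Step 18. The C9 ketone lies between a quaternary and a tertiary carbon, so addition may lose to enolisation towards C8, or the nucleophile may enter from the α face. The fallback sets out from 22 and returns at 23; it replaces nucleophilic attack on the carbonyl by electrophilic attack on an alkene. Lombardo methylenation (Zn, CH2Br2, TiCl4) would give the 9(11)-exocyclic alkene F7. mCPBA should epoxidise it from the α face, anti to the axial C20, to give the 9α,11-epoxide F8. Excess dimethylsulfonium methylide (Me3S+ I−, n-BuLi) would open the epoxide at C11 and eliminate dimethyl sulfide (one-carbon homologation of an epoxide to an allylic alcohol), giving 23.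

Step 7. Face discrimination by the copper complex may be incomplete, or catalyst turnover may be slowed by the chelating product, so the adduct may form with insufficient enantiomeric purity. The fallback sets out from 5 and 10 and returns at 14; it moves the absolute control to a later reagent-controlled reduction. An achiral Lewis acid (Cu(OTf)2 with 2,2′-bipyridine) would give racemic adduct, that is 11 together with its enantiomer ent-11 F9. Steps 8 and 9 would then give 12 with ent-12 F10 and 13 with ent-13 F11. Corey–Bakshi–Shibata reduction with the (S)-2-methyl-oxazaborolidine and catecholborane would reduce the C6 ketone of 13 quickly (catalyst and substrate both favour α-face delivery) and that of ent-13 F11 slowly (mismatched), so 14 would be obtained by kinetic resolution.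

Further compounds
F1 | step 9 | C5=C6 dienol acetate of 11 | CC1=CC(OC(C)=O)=C2[C@H](C(=O)OCc3ccccc3)C(O[Si](C)(C)C(C)(C)C)=CC[C@]2(C(=O)OC)C1=O
F2 | step 9 | β-keto ester with C5=C6 dienol acetate (C4 epimers and enol) | CC1=CC(OC(C)=O)=C2C(C(=O)OCc3ccccc3)C(=O)CC[C@]2(C(=O)OC)C1=O
F3 | step 9 | C4-methylated dienol acetate (4α-CH3, 4β-CO2Bn) | CC1=CC(OC(C)=O)=C2[C@@](C)(C(=O)OCc3ccccc3)C(=O)CC[C@]2(C(=O)OC)C1=O
F4 | step 9 | trans-fused ene-trione (5α-H, C7=C8, 3,6,9-trione) | CC1=CC(=O)[C@@H]2[C@](C(=O)OC)(CCC(=O)[C@]2(C)C(=O)OCc2ccccc2)C1=O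
F5 | step 9 | saturated trans-fused 3,6,9-trione (8α-CH3) | C[C@@H]1CC(=O)[C@@H]2[C@](C(=O)OC)(CCC(=O)[C@]2(C)C(=O)OCc2ccccc2)C1=O
F6 | step 9 | C3 dithiolane of F5 | C[C@@H]1CC(=O)[C@@H]2[C@](C(=O)OC)(CCC3(SCCS3)[C@]2(C)C(=O)OCc2ccccc2)C1=O
F7 | step 18 | 9(11)-exocyclic alkene | C[C@@H]1C[C@@H](O[Si](C)(C)C(C)(C)C)[C@@H]2[C@]3(CCC[C@]2(C)C(=O)OC3)C1=C
F8 | step 18 | 9α,11-epoxide | C[C@@H]1C[C@@H](O[Si](C)(C)C(C)(C)C)[C@@H]2[C@]3(CCC[C@]2(C)C(=O)OC3)[C@@]1(O2)C2
F9 | step 7 | ent-11 | CC1=CC(=O)[C@H]2[C@@H](C(=O)OCc3ccccc3)C(O[Si](C)(C)C(C)(C)C)=CC[C@@]2(C(=O)OC)C1=O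
F10 | step 7 | ent-12 (C8 epimers) | CC1CC(=O)[C@H]2[C@@H](C(=O)OCc3ccccc3)C(O[Si](C)(C)C(C)(C)C)=CC[C@@]2(C(=O)OC)C1=O
F11 | step 7 | ent-13 | C[C@H]1CC(=O)[C@H]2[C@@](C(=O)OC)(CC=C(O[Si](C)(C)C(C)(C)C)[C@@H]2C(=O)OCc2ccccc2)C1=O
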